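Ring B is not brought in as an arene but grown on the finished chromone: its bonds C1'–C2' and C5'–C6' are cut, leaving a 2-ethynylchromone and a 2,4-dialkoxyfuran. The step exploits the oxygen pattern of ring B: the oxygens at C2' and C5' stand para (the two ends of the furan diene, joined by the bridge oxygen), the oxygen at C4' sits on the furan, and C3' and C6' carry hydrogen. One cycloaddition with bridge opening should therefore deliver ring B with 2'-OMe, 4'-OBn and free 5'-OH. The precursor is the fully oxygenated 5,7-bis(benzyloxy)-3,6,8-trimethoxy-2-ethynylchromone, made from a phloroglucinol ether; the labile furan is made last and used at once.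

Key step: step 9

Remark: furan 15 is acid-labile and is carried as a cold, filtered solution straight into step 9; bicycle 16 is racemic and transient, so it is drawn without descriptors, and neither 17 nor 18 has a stereocentre.

Step 1
Reactants: 1 1,3,5-tris(benzyloxy)benzene
Product: 2 1,3,5-tris(benzyloxy)-2,4-dibromobenzene
Conditions: NBS (2.05 equiv), CH2Cl2, −20 °C → rt
Reagents that add atoms: N-bromosuccinimide, O=C1CCC(=O)N1Br
Why: Electrophilic aromatic bromination of the phloroglucinol triether at two of its three equivalent positions, each bromine slowing the next substitution so that two equivalents should stop at the dibromide.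

Step 2
Reactants: 2 1,3,5-tris(benzyloxy)-2,4-dibromobenzene
Product: 3 1,3,5-tris(benzyloxy)-2,4-dimethoxybenzene
Conditions: NaOMe (excess, in MeOH), CuI (cat.), DMF, 110 °C
Reagents that add atoms: sodium methoxide, C[O-].[Na+]
Why: Copper-catalysed Ullmann-type C–O coupling replaces both aryl bromides by methoxide; flanking ether oxygens are tolerated and benzyl ethers are inert to NaOMe.

Step 3
Reactants: 3 1,3,5-tris(benzyloxy)-2,4-dimethoxybenzene; 4 methoxyacetyl chloride
Product: 6 1-[4,6-bis(benzyloxy)-2-hydroxy-3,5-dimethoxyphenyl]-2-methoxyethan-1-one, via tribenzyl ketone 5 (not isolated)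
Conditions: TiCl4, CH2Cl2, −40 → 0 °C; then BCl3 (1.1 equiv), −78 → −20 °C; aq. NaHCO3
Reagents that add atoms: none
Why: Friedel–Crafts acylation at the only free ring position, then chelation-directed cleavage of one of the two equivalent ortho benzyl ethers by BCl3 through the ketone–boron chelate, which should stop after one benzyl group because the carbonyl is then tied up.

Step 4
Reactants: 6 1-[4,6-bis(benzyloxy)-2-hydroxy-3,5-dimethoxyphenyl]-2-methoxyethan-1-one
Product: 9 5,7-bis(benzyloxy)-3,6,8-trimethoxy-2-methyl-4H-chromen-4-one, via aryl acetate 7 (not isolated), via 1,3-diketone 8 (not isolated)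
Conditions: Ac2O, NaOAc, 150 °C
Reagents that add atoms: acetic anhydride, CC(=O)OC(C)=O
Why: Kostanecki–Robinson chromone synthesis: O-acetylation to 7, acetyl transfer to the methoxy-bearing α-carbon (Baker–Venkataraman type) to 8 and cyclodehydration give the 3-methoxy-2-methylchromone, the 3-methoxy group leaving no site for C3 acylation.

Step 5
Reactants: 9 5,7-bis(benzyloxy)-3,6,8-trimethoxy-2-methyl-4H-chromen-4-one
Product: 10 5,7-bis(benzyloxy)-3,6,8-trimethoxy-4-oxo-4H-chromene-2-carbaldehyde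
Conditions: SeO2, 1,4-dioxane, reflux
Reagents that add atoms: selenium dioxide, O=[Se]=O
Why: Riley oxidation: the C2 methyl group is the enolisable γ-position of the pyranone and should be oxidised to the aldehyde, as with 2-methylchromones and O-alkylmaltols, while the benzyl ethers are left alone.

Step 6
Reactants: 10 5,7-bis(benzyloxy)-3,6,8-trimethoxy-4-oxo-4H-chromene-2-carbaldehyde
Product: 11 5,7-bis(benzyloxy)-2-ethynyl-3,6,8-trimethoxy-4H-chromen-4-one
Conditions: dimethyl (1-diazo-2-oxopropyl)phosphonate, K2CO3, MeOH–THF, 0 °C → rt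
Reagents that add atoms: dimethyl (1-diazo-2-oxopropyl)phosphonate, COP(=O)(OC)C(=[N+]=[N-])C(C)=O
Why: Ohira–Bestmann variant of the Seyferth–Gilbert homologation: the diazomethylphosphonate anion made in the flask adds to the aldehyde, and the diazoalkene loses N2 and undergoes a 1,2-hydrogen shift to the terminal alkyne under carbonate conditions mild enough for the pyranone ring.

Step 7
Reactants: 12 tetronic acid
Product: 13 4-(benzyloxy)furan-2(5H)-one
Conditions: BnOH, TsOH·H2O (cat.), toluene, reflux, Dean–Stark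
Reagents that add atoms: benzyl alcohol, OCc1ccccc1
Why: Acid-catalysed O-alkylation (vinylogous Fischer esterification) of the enolic 4-hydroxyl, driven by azeotropic removal of water, gives the 4-alkoxybutenolide and avoids the C3-alkylation seen with benzyl halides and base.

Step 8
Reactants: 13 4-(benzyloxy)furan-2(5H)-one
Product: 15 4-(benzyloxy)-2-methoxyfuran, via furanium salt 14 (not isolated)
Conditions: Me3OBF4 (1.0 equiv), CH2Cl2, 0 °C → rt; then iPr2NEt, −78 → 0 °C; pentane, filtration under Ar; solution used at once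
Reagents that add atoms: trimethyloxonium tetrafluoroborate, C[O+](C)C.F[B-](F)(F)F
Why: Proposed new method: the carbonyl oxygen of the vinylogous carbonate is its most nucleophilic site and should be methylated by the oxonium salt to the furanium ion 14, which is stabilised by three oxygens and whose C5–H bonds are acidic because their loss gives the aromatic furan, so a hindered amine that cannot dealkylate the cation should deprotonate it cleanly; the closest known reaction type is the Meerwein O-alkylation of lactones to lactonium salts followed by deprotonation to ketene acetals, together with the O-methylation of 4-alkoxy-2-pyranones to 2,4-dialkoxypyrylium salts.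

Step 9
Reactants: 11 5,7-bis(benzyloxy)-2-ethynyl-3,6,8-trimethoxy-4H-chromen-4-one; 15 4-(benzyloxy)-2-methoxyfuran
Product: 17 5,7-bis(benzyloxy)-2-[4-(benzyloxy)-5-hydroxy-2-methoxyphenyl]-3,6,8-trimethoxy-4H-chromen-4-one, via oxanorbornadiene 16 (not isolated)
Conditions: 15 (3 equiv), toluene, 80 °C, sealed tube, Ar; then SiO2, CH2Cl2, rt
Reagents that add atoms: none
Why: A thermal [4+2] cycloaddition joins the HOMO of the doubly donor-substituted furan to the LUMO of the alkyne, which is the far end of the conjugated system O=C4–C3=C2–C≡C of ring C, and adduct 16 then ionises at its ketal bridgehead and tautomerises to the phenol; the closest known reaction type is the Diels–Alder addition of 2-alkoxy- and 2-silyloxyfurans to acetylenic esters and ketones with spontaneous opening to 4-alkoxyphenols. Ring B is the only ring closed, as a six-membered carbocycle by intermolecular cycloaddition that forms C1'–C2' and C5'–C6' together, after which the oxygen bridge is opened by heterolysis of its C2'–O bond. The two bridgehead centres of racemic 16 disappear on aromatisation, so no stereocentre has to be controlled. The step needs regioselective addition, which should follow because furan C5, the diene terminus with the largest HOMO coefficient (β-carbon of the 4-benzyloxy enol ether and vinylogous to the 2-methoxy group), pairs with the unsubstituted and most electrophilic alkyne carbon (C6') and leaves the methoxy-bearing C2 to bond to C1'. It also needs one direction of bridge opening, which should follow because only the C2' cation is an oxocarbenium ion stabilised by the methoxy group and, through C3'=C4', by the benzyloxy group, so the bridge oxygen stays on C5' and loss of H5' gives the 5'-phenol.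

Step 10
Reactants: 17 5,7-bis(benzyloxy)-2-[4-(benzyloxy)-5-hydroxy-2-methoxyphenyl]-3,6,8-trimethoxy-4H-chromen-4-one
Product: 18 5,7,4',5'-tetrahydroxy-3,6,8,2'-tetramethoxyflavone
Conditions: H2 (1 atm), Pd/C, EtOAc–MeOH, rt
Reagents that add atoms: none
Why: Catalytic hydrogenolysis cleaves the three aryl benzyl ethers to toluene, the routine last step for benzyl-protected flavones; the tetrasubstituted C2=C3 bond and the aryl methyl ethers should not be affected.

Compound list
1 | 1,3,5-tris(benzyloxy)benzene | c1ccc(COc2cc(OCc3ccccc3)cc(OCc3ccccc3)c2)cc1 | starting material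
2 | 1,3,5-tris(benzyloxy)-2,4-dibromobenzene | Brc1c(OCc2ccccc2)cc(OCc2ccccc2)c(Br)c1OCc1ccccc1 | intermediate
3 | 1,3,5-tris(benzyloxy)-2,4-dimethoxybenzene | COc1c(OCc2ccccc2)cc(OCc2ccccc2)c(OC)c1OCc1ccccc1 | intermediate
4 | methoxyacetyl chloride | COCC(Cl)=O | starting material
5 | 2-methoxy-1-[2,4,6-tris(benzyloxy)-3,5-dimethoxyphenyl]ethan-1-one (tribenzyl ketone) | COCC(=O)c1c(OCc2ccccc2)c(OC)c(OCc2ccccc2)c(OC)c1OCc1ccccc1 | intermediate
6 | 1-[4,6-bis(benzyloxy)-2-hydroxy-3,5-dimethoxyphenyl]-2-methoxyethan-1-one | COCC(=O)c1c(O)c(OC)c(OCc2ccccc2)c(OC)c1OCc1ccccc1 | intermediate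
7 | 3,5-bis(benzyloxy)-4,6-dimethoxy-2-(methoxyacetyl)phenyl acetate (aryl acetate) | COCC(=O)c1c(OC(C)=O)c(OC)c(OCc2ccccc2)c(OC)c1OCc1ccccc1 | intermediate
8 | 1-[4,6-bis(benzyloxy)-2-hydroxy-3,5-dimethoxyphenyl]-2-methoxybutane-1,3-dione (racemic, enolisable) | COC(C(C)=O)C(=O)c1c(O)c(OC)c(OCc2ccccc2)c(OC)c1OCc1ccccc1 | intermediate
9 | 5,7-bis(benzyloxy)-3,6,8-trimethoxy-2-methyl-4H-chromen-4-one | Cc1oc2c(OC)c(OCc3ccccc3)c(OC)c(OCc3ccccc3)c2c(=O)c1OC | intermediate
10 | 5,7-bis(benzyloxy)-3,6,8-trimethoxy-4-oxo-4H-chromene-2-carbaldehyde | O=Cc1oc2c(OC)c(OCc3ccccc3)c(OC)c(OCc3ccccc3)c2c(=O)c1OC | intermediate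
11 | 5,7-bis(benzyloxy)-2-ethynyl-3,6,8-trimethoxy-4H-chromen-4-one | C#Cc1oc2c(OC)c(OCc3ccccc3)c(OC)c(OCc3ccccc3)c2c(=O)c1OC | intermediate
12 | tetronic acid (furan-2,4(3H,5H)-dione) | O=C1CC(=O)CO1 | starting material
13 | 4-(benzyloxy)furan-2(5H)-one | O=C1C=C(OCc2ccccc2)CO1 | intermediate
14 | 4-(benzyloxy)-2-methoxy-5H-furan-1-ium tetrafluoroborate (O-methylated lactone, charge shared by the three oxygens) | COC1=[O+]CC(OCc2ccccc2)=C1.F[B-](F)(F)F | intermediate
15 | 4-(benzyloxy)-2-methoxyfuran | COc1cc(OCc2ccccc2)co1 | intermediate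
16 | 5,7-bis(benzyloxy)-2-[5-(benzyloxy)-1-methoxy-7-oxabicyclo[2.2.1]hepta-2,5-dien-2-yl]-3,6,8-trimethoxy-4H-chromen-4-one (racemic; bridgeheads C1 and C4 joined by O7) | COC12OC(C(OCc3ccccc3)=C1)C=C2c1oc2c(OC)c(OCc3ccccc3)c(OC)c(OCc3ccccc3)c2c(=O)c1OC | intermediate
17 | 5,7-bis(benzyloxy)-2-[4-(benzyloxy)-5-hydroxy-2-methoxyphenyl]-3,6,8-trimethoxy-4H-chromen-4-one | COc1cc(OCc2ccccc2)c(O)cc1-c1oc2c(OC)c(OCc3ccccc3)c(OC)c(OCc3ccccc3)c2c(=O)c1OC | intermediate
18 | 5,7,4',5'-tetrahydroxy-3,6,8,2'-tetramethoxyflavone (no stereocentre) | COc1cc(O)c(O)cc1-c1oc2c(OC)c(O)c(OC)c(O)c2c(=O)c1OC | target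

Total step count: 10.
Longest linear sequence: 8 steps (steps 1–6, 9 and 10); the furan branch (steps 7 and 8) joins at step 9.

Steps most likely to fail

Step 8 (proposed method). The furanium ion may hand its methyl or benzyl group to unreacted lactone or to the amine faster than it loses the C5 proton, and the dialkoxyfuran may be hydrolysed back to a butenolide by traces of acid during isolation. The fallback uses known chemistry, sets out from 13 and comes back at 18. Lactone 13 is O-silylated with TBSOTf and Et3N in CH2Cl2 at 0 °C, the standard siloxyfuran formation of tetronates, to give 4-(benzyloxy)-2-[(tert-butyldimethylsilyl)oxy]furan F1. F1 and alkyne 11 are heated as in step 9 and should pass through 5,7-bis(benzyloxy)-2-{5-(benzyloxy)-1-[(tert-butyldimethylsilyl)oxy]-7-oxabicyclo[2.2.1]hepta-2,5-dien-2-yl}-3,6,8-trimethoxy-4H-chromen-4-one F2 to 5,7-bis(benzyloxy)-2-{4-(benzyloxy)-2-[(tert-butyldimethylsilyl)oxy]-5-hydroxyphenyl}-3,6,8-trimethoxy-4H-chromen-4-one F3. The free 5'-phenol is capped with 4-methoxybenzyl chloride and K2CO3 in acetone to give 5,7-bis(benzyloxy)-2-{4-(benzyloxy)-2-[(tert-butyldimethylsilyl)oxy]-5-[(4-methoxybenzyl)oxy]phenyl}-3,6,8-trimethoxy-4H-chromen-4-one F4. CsF and MeI in DMF then exchange the 2'-silyl group for methyl to give 5,7-bis(benzyloxy)-2-{4-(benzyloxy)-2-methoxy-5-[(4-methoxybenzyl)oxy]phenyl}-3,6,8-trimethoxy-4H-chromen-4-one F5. Hydrogenolysis under the conditions of step 10 removes the three benzyl groups and the 4-methoxybenzyl group and gives 18.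

Step 9. The alkyne is activated only through the C2=C3 bond of ring C and the 3-methoxy group is a donor, so cycloaddition may be slower than decomposition of the furan. The reaction may also stop at an open-chain adduct in which furan C5 has added to the alkyne without ring closure. The fallback is a Baker–Venkataraman flavone synthesis that sets out from 6 and comes back at 18. Commercial 2,4,5-trihydroxybenzaldehyde is benzylated at its two non-chelated hydroxyls (BnBr, K2CO3, DMF) to 4,5-bis(benzyloxy)-2-hydroxybenzaldehyde F6 and methylated (MeI, K2CO3, acetone) to 4,5-bis(benzyloxy)-2-methoxybenzaldehyde F7. Pinnick oxidation (NaClO2, NaH2PO4, 2-methyl-2-butene) gives 4,5-bis(benzyloxy)-2-methoxybenzoic acid F8, and oxalyl chloride with catalytic DMF gives 4,5-bis(benzyloxy)-2-methoxybenzoyl chloride F9. F9 acylates the phenol of 6 (pyridine, DMAP) to 3,5-bis(benzyloxy)-4,6-dimethoxy-2-(methoxyacetyl)phenyl 4,5-bis(benzyloxy)-2-methoxybenzoate F10. LiN(SiMe3)2 in THF (−78 → 0 °C) moves the aroyl group to carbon and gives racemic 1-[4,6-bis(benzyloxy)-2-hydroxy-3,5-dimethoxyphenyl]-3-[4,5-bis(benzyloxy)-2-methoxyphenyl]-2-methoxypropane-1,3-dione F11. TsOH in warm toluene closes ring C to 5,7-bis(benzyloxy)-2-[4,5-bis(benzyloxy)-2-methoxyphenyl]-3,6,8-trimethoxy-4H-chromen-4-one F12, and hydrogenolysis as in step 10 gives 18.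

Step 3. The Lewis-acid complex of methoxyacetyl chloride may lose carbon monoxide and alkylate the ring instead of acylating it, and more than one benzyl ether may be cleaved. The fallback sets out from 3 and comes back at 6. Vilsmeier–Haack formylation (POCl3, DMF, 0 → 60 °C) gives 2,4,6-tris(benzyloxy)-3,5-dimethoxybenzaldehyde F13. Methoxymethyllithium (from Bu3SnCH2OMe and n-BuLi, THF, −78 °C) adds to give racemic 2-methoxy-1-[2,4,6-tris(benzyloxy)-3,5-dimethoxyphenyl]ethan-1-ol F14. Dess–Martin periodinane oxidises F14 to ketone 5, now isolated, and BCl3 (1.1 equiv, CH2Cl2, −78 °C) removes one ortho benzyl group to give 6.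

Further compounds
F1 | step 8 | 4-(benzyloxy)-2-[(tert-butyldimethylsilyl)oxy]furan | CC(C)(C)[Si](C)(C)Oc1cc(OCc2ccccc2)co1
F2 | step 8 | 5,7-bis(benzyloxy)-2-{5-(benzyloxy)-1-[(tert-butyldimethylsilyl)oxy]-7-oxabicyclo[2.2.1]hepta-2,5-dien-2-yl}-3,6,8-trimethoxy-4H-chromen-4-one (racemic, not isolated) | CC(C)(C)[Si](C)(C)OC12OC(C(OCc3ccccc3)=C1)C=C2c1oc2c(OC)c(OCc3ccccc3)c(OC)c(OCc3ccccc3)c2c(=O)c1OC
F3 | step 8 | 5,7-bis(benzyloxy)-2-{4-(benzyloxy)-2-[(tert-butyldimethylsilyl)oxy]-5-hydroxyphenyl}-3,6,8-trimethoxy-4H-chromen-4-one | CC(C)(C)[Si](C)(C)Oc1cc(OCc2ccccc2)c(O)cc1-c1oc2c(OC)c(OCc3ccccc3)c(OC)c(OCc3ccccc3)c2c(=O)c1OC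
F4 | step 8 | 5,7-bis(benzyloxy)-2-{4-(benzyloxy)-2-[(tert-butyldimethylsilyl)oxy]-5-[(4-methoxybenzyl)oxy]phenyl}-3,6,8-trimethoxy-4H-chromen-4-one | CC(C)(C)[Si](C)(C)Oc1cc(OCc2ccccc2)c(OCc2ccc(OC)cc2)cc1-c1oc2c(OC)c(OCc3ccccc3)c(OC)c(OCc3ccccc3)c2c(=O)c1OC
F5 | step 8 | 5,7-bis(benzyloxy)-2-{4-(benzyloxy)-2-methoxy-5-[(4-methoxybenzyl)oxy]phenyl}-3,6,8-trimethoxy-4H-chromen-4-one | COc1cc(OCc2ccccc2)c(OCc2ccc(OC)cc2)cc1-c1oc2c(OC)c(OCc3ccccc3)c(OC)c(OCc3ccccc3)c2c(=O)c1OC
F6 | step 9 | 4,5-bis(benzyloxy)-2-hydroxybenzaldehyde | O=Cc1cc(OCc2ccccc2)c(OCc2ccccc2)cc1O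
F7 | step 9 | 4,5-bis(benzyloxy)-2-methoxybenzaldehyde | COc1cc(OCc2ccccc2)c(OCc2ccccc2)cc1C=O
F8 | step 9 | 4,5-bis(benzyloxy)-2-methoxybenzoic acid | COc1cc(OCc2ccccc2)c(OCc2ccccc2)cc1C(=O)O
F9 | step 9 | 4,5-bis(benzyloxy)-2-methoxybenzoyl chloride | COc1cc(OCc2ccccc2)c(OCc2ccccc2)cc1C(Cl)=O
F10 | step 9 | 3,5-bis(benzyloxy)-4,6-dimethoxy-2-(methoxyacetyl)phenyl 4,5-bis(benzyloxy)-2-methoxybenzoate | COCC(=O)c1c(OC(=O)c2cc(OCc3ccccc3)c(OCc3ccccc3)cc2OC)c(OC)c(OCc2ccccc2)c(OC)c1OCc1ccccc1
F11 | step 9 | 1-[4,6-bis(benzyloxy)-2-hydroxy-3,5-dimethoxyphenyl]-3-[4,5-bis(benzyloxy)-2-methoxyphenyl]-2-methoxypropane-1,3-dione (racemic, enolisable) | COC(C(=O)c1cc(OCc2ccccc2)c(OCc2ccccc2)cc1OC)C(=O)c1c(O)c(OC)c(OCc2ccccc2)c(OC)c1OCc1ccccc1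
F12 | step 9 | 5,7-bis(benzyloxy)-2-[4,5-bis(benzyloxy)-2-methoxyphenyl]-3,6,8-trimethoxy-4H-chromen-4-one | COc1cc(OCc2ccccc2)c(OCc2ccccc2)cc1-c1oc2c(OC)c(OCc3ccccc3)c(OC)c(OCc3ccccc3)c2c(=O)c1OC
F13 | step 3 | 2,4,6-tris(benzyloxy)-3,5-dimethoxybenzaldehyde | COc1c(OCc2ccccc2)c(C=O)c(OCc2ccccc2)c(OC)c1OCc1ccccc1
F14 | step 3 | 2-methoxy-1-[2,4,6-tris(benzyloxy)-3,5-dimethoxyphenyl]ethan-1-ol (racemic) | COCC(O)c1c(OCc2ccccc2)c(OC)c(OCc2ccccc2)c(OC)c1OCc1ccccc1
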